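**Retrosynthetic overview**
1. Target 11 is all-E (5R,6R)-5,6-dihydroxy-5,6-dihydro-10'-apo-β-caroten-10'-al (C27, trans-diol). Cut C11'=C12' (Wittig with a masked formylmethylene ylide) to reach C25 aldehyde 9.
2. Cut C11=C12 of 9 (Wittig) to reach C15 phosphonium salt 5 and the commercial C10 dialdehyde 6.
3. Salt 5 comes from diol ketone 3 by vinyl Grignard addition and PPh3·HBr allylic transposition, which makes C9=C10.
4. Ketone 3 comes from β-ionone 1: both C–O bonds at C5 and C6, and both stereocenters, are made first by one catalytic enantioselective anti-dihydroxylation.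
5. Rings: cyclohexane ring A is carried intact from 1; the only ring formed is the transient oxirane (ring B) in step 1, opened in the same flask.

Numbering: carotenoid numbering is used. Ring C1 is the CMe2 carbon, C5 bears CH3, C6 bears the chain; the chain runs C7 to C15, then C15' down to C10' (CHO). (S,S)-PDP is (2S,2'S)-1,1'-bis(pyridin-2-ylmethyl)-2,2'-bipyrrolidine. Steps 4 and 5 are run under argon in dim light.

Assumption: the (S,S)-catalyst is taken to give the (5S,6R)-epoxide and acid opening is taken to occur at C5; the commercial (R,R)-complex is used instead if the first run shows the opposite sense.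

**Step 1**
Reactants: 1 β-ionone
Product: 3 (5R,6R)-5,6-dihydroxy-5,6-dihydro-β-ionone, via (5S,6R)-epoxide 2 (not isolated)
Conditions: [Mn(OTf)2((S,S)-PDP)] (1 mol%), 2-ethylhexanoic acid (2 equiv), 50% aq. H2O2 (1.2 equiv, slow addition), MeCN, −30 °C; then 5% aq. HClO4, THF, 0 °C to rt
Reagents that add atoms: hydrogen peroxide OO; water O
Why: Proposed new method: a catalytic enantioselective anti-dihydroxylation of a tetrasubstituted alkene in one operation, in which the divalent manganese precatalyst, H2O2 and the carboxylic acid give an electrophilic oxo-manganese carboxylate (formally pentavalent manganese) that transfers oxygen to the most electron-rich π bond, the ring C5=C6 alkene twisted out of conjugation with the enone (the site peracids also attack), while the chiral pocket reads the four very different alkene substituents (CMe2 against CH2, flat enone arm against CH3) and sets C6 in (5S,6R)-epoxide 2, after which aqueous acid opens the protonated oxirane by backside attack of water at C5 only (cationic character at C6 is disfavoured by the vinylogous acyl group and C6 is shielded by C1), so C6–O is retained, C5 is inverted and the trans (5R,6R)-diol results; the closest known reaction types are aminopyridine-manganese/H2O2 asymmetric epoxidation of enones and chromenes and the racemic peracid epoxidation/acid hydrolysis sequence, neither shown for the tetrasubstituted γ,δ-alkene of a dienone or as an asymmetric anti-dihydroxylation.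

**Step 2**
Reactants: 3 (5R,6R)-5,6-dihydroxy-5,6-dihydro-β-ionone
Product: 4 vinyl carbinol triol (1R,2R)-1-[(1E)-3-hydroxy-3-methylpenta-1,4-dien-1-yl]-2,6,6-trimethylcyclohexane-1,2-diol
Conditions: CH2=CHMgBr (3.5 equiv), THF, −20 °C to 0 °C; then H2O
Reagents that add atoms: vinylmagnesium bromide C=C[Mg]Br
Why: Grignard 1,2-addition to the enone carbonyl (the vinyl-β-ionol reaction); two equivalents are consumed by the tertiary hydroxyls as inert alkoxides, and the new C9 carbinol forms as an epimer mixture that is erased in step 3.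

**Step 3**
Reactants: 4 vinyl carbinol triol
Product: 5 [(2E,4E)-5-[(1R,2R)-1,2-dihydroxy-2,6,6-trimethylcyclohexyl]-3-methylpenta-2,4-dien-1-yl]triphenylphosphonium bromide
Conditions: PPh3·HBr (1.05 equiv), MeOH, 0 °C to rt; crystallise from EtOAc/acetone
Reagents that add atoms: triphenylphosphine hydrobromide [Br-].c1ccc(cc1)[PH+](c1ccccc1)c1ccccc1
Why: Acid-mediated allylic transposition to a phosphonium salt: the bis-allylic C9 hydroxyl ionises far more easily than the ring hydroxyls, and PPh3 traps the pentadienyl cation at its primary terminus to give the 9E trisubstituted alkene, leaving C5 and C6 untouched.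

**Step 4**
Reactants: 5 C15 phosphonium bromide; 6 (2E,4E,6E)-2,7-dimethylocta-2,4,6-trienedial
Product: 9 all-E (5R,6R)-5,6-dihydroxy-5,6-dihydro-12'-apo-β-caroten-12'-al, via phosphorus ylide 7 (not isolated), via 11Z-aldehyde 8 (not isolated)
Conditions: NaOMe (1.1 equiv), MeOH/CH2Cl2, −10 °C, added to 6 (2.5 equiv), 0 °C to rt; then I2 (1 mol%), CH2Cl2, rt, daylight
Reagents that add atoms: none
Why: Wittig olefination of a semi-stabilised allylic ylide with one aldehyde of the symmetric dial (excess dial ensures mono-reaction), followed by iodine-catalysed equilibration of the hindered 11Z isomer to all-E; the tertiary hydroxyls do not react.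

**Step 5**
Reactants: 9 all-E C25 diol aldehyde
Product: 11 all-E (5R,6R)-5,6-dihydroxy-5,6-dihydro-10'-apo-β-caroten-10'-al (target CNP0235139.1), via dioxolane acetal 10 (not isolated)
Conditions: (1,3-dioxolan-2-ylmethyl)triphenylphosphonium bromide (2 equiv), KOtBu (2 equiv), THF, 0 °C to rt; then PPTS (0.2 equiv), THF/H2O 4:1, rt
Reagents that add atoms: (1,3-dioxolan-2-ylmethyl)triphenylphosphonium bromide [Br-].C1COC(O1)C[P+](c1ccccc1)(c1ccccc1)c1ccccc1; water O
Why: Wittig two-carbon homologation with a masked formylmethylene ylide, then hydrolysis of the polyene-conjugated acetal under a pyridinium buffer too weak to ionise the C6 hydroxyl; the delocalised oxocarbenium ion of the hydrolysis lets the new C11'=C12' bond relax to E.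

**Compound list**
1 | β-ionone, (3E)-4-(2,6,6-trimethylcyclohex-1-en-1-yl)but-3-en-2-one | CC(=O)/C=C/C1=C(C)CCCC1(C)C | starting material
2 | (5S,6R)-5,6-epoxy-5,6-dihydro-β-ionone, (3E)-4-[(1R,6S)-2,2,6-trimethyl-7-oxabicyclo[4.1.0]heptan-1-yl]but-3-en-2-one | CC(=O)/C=C/[C@]12O[C@@]1(C)CCCC2(C)C | intermediate
3 | (5R,6R)-5,6-dihydroxy-5,6-dihydro-β-ionone, (3E)-4-[(1R,2R)-1,2-dihydroxy-2,6,6-trimethylcyclohexyl]but-3-en-2-one (trans-diol) | CC(=O)/C=C/[C@@]1(O)C(C)(C)CCC[C@@]1(C)O | intermediate
4 | (1R,2R)-1-[(1E)-3-hydroxy-3-methylpenta-1,4-dien-1-yl]-2,6,6-trimethylcyclohexane-1,2-diol (both C9 epimers) | C=CC(C)(O)/C=C/[C@@]1(O)C(C)(C)CCC[C@@]1(C)O | intermediate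
5 | [(2E,4E)-5-[(1R,2R)-1,2-dihydroxy-2,6,6-trimethylcyclohexyl]-3-methylpenta-2,4-dien-1-yl]triphenylphosphonium bromide | C(/C=C(C)/C=C/[C@@]1(O)C(C)(C)CCC[C@@]1(C)O)[P+](c1ccccc1)(c1ccccc1)c1ccccc1.[Br-] | intermediate
6 | (2E,4E,6E)-2,7-dimethylocta-2,4,6-trienedial (C10 dialdehyde) | O=C/C(C)=C/C=C/C=C(C)/C=O | starting material
7 | ylide of 5, [(2E,4E)-5-[(1R,2R)-1,2-dihydroxy-2,6,6-trimethylcyclohexyl]-3-methylpenta-2,4-dien-1-ylidene]triphenylphosphorane | C(/C=C(C)/C=C/[C@@]1(O)C(C)(C)CCC[C@@]1(C)O)=P(c1ccccc1)(c1ccccc1)c1ccccc1 | intermediate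
8 | 11Z isomer of 9, (2E,4E,6E,8Z,10E,12E)-13-[(1R,2R)-1,2-dihydroxy-2,6,6-trimethylcyclohexyl]-2,7,11-trimethyltrideca-2,4,6,8,10,12-hexaenal | O=C/C(C)=C/C=C/C=C(C)/C=C\C=C(C)\C=C\[C@@]1(O)C(C)(C)CCC[C@@]1(C)O | intermediate
9 | (5R,6R)-5,6-dihydroxy-5,6-dihydro-12'-apo-β-caroten-12'-al, (2E,4E,6E,8E,10E,12E)-13-[(1R,2R)-1,2-dihydroxy-2,6,6-trimethylcyclohexyl]-2,7,11-trimethyltrideca-2,4,6,8,10,12-hexaenal | O=C/C(C)=C/C=C/C=C(C)/C=C/C=C(C)/C=C/[C@@]1(O)C(C)(C)CCC[C@@]1(C)O | intermediate
10 | 2-[(3E,5E,7E,9E,11E,13E)-14-[(1R,2R)-1,2-dihydroxy-2,6,6-trimethylcyclohexyl]-3,8,12-trimethyltetradeca-1,3,5,7,9,11,13-heptaen-1-yl]-1,3-dioxolane (1E/1Z mixture) | O1CCOC1C=C/C(C)=C/C=C/C=C(C)/C=C/C=C(C)/C=C/[C@@]1(O)C(C)(C)CCC[C@@]1(C)O | intermediate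
11 | (5R,6R)-5,6-dihydroxy-5,6-dihydro-10'-apo-β-caroten-10'-al, (2E,4E,6E,8E,10E,12E,14E)-15-[(1R,2R)-1,2-dihydroxy-2,6,6-trimethylcyclohexyl]-4,9,13-trimethylpentadeca-2,4,6,8,10,12,14-heptaenal | CC(/C=C/C=O)=C\C=C\C=C(C)\C=C\C=C(C)\C=C\[C@@]1(O)C(C)(C)CCC[C@@]1(C)O | target

**Step count and risks**
Total steps: 5. Longest linear sequence: 5 (1 → 3 → 4 → 5 → 9 → 11).

Three steps most likely to fail:

Step 1 (proposed new method). The risks are modest enantioselectivity on a tetrasubstituted alkene, competing oxidation at C7=C8 or C4–H, and any water attack at C6, which would give the mirror-image diol and lower the ee. The ee of 3 is checked by chiral HPLC and raised by recrystallisation if needed. The fallback uses known chemistry, sets out from 1 and comes back at 3. mCPBA in CH2Cl2 at 0 °C epoxidises C5=C6 without facial control and gives 2 together with its mirror image (5R,6S)-5,6-epoxy-5,6-dihydro-β-ionone F1. 5% aqueous HClO4 in THF opens both at C5 to the racemic trans-diol, that is 3 together with (5S,6S)-5,6-dihydroxy-5,6-dihydro-β-ionone F2. Preparative chiral SFC on an amylose tris(3,5-dimethylphenylcarbamate) phase removes F2 and returns 3.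

Step 3. The pentadienyl cation sits next to the C5/C6 diol, so a ring hydroxyl could trap it (spiro-dihydrofuran), a ring bond could shift to C7, or C6 could epimerise; 9Z content is a lesser issue. The fallback avoids any cation, sets out from 3 and comes back at 5. Horner–Wadsworth–Emmons reaction of 3 with triethyl phosphonoacetate (NaH, THF, 0 °C to 50 °C) gives ethyl (2E,4E)-5-[(1R,2R)-1,2-dihydroxy-2,6,6-trimethylcyclohexyl]-3-methylpenta-2,4-dienoate F3, with the 9Z isomer removed by chromatography. iBu2AlH in toluene at −78 °C gives the primary allylic alcohol (1R,2R)-1-[(1E,3E)-5-hydroxy-3-methylpenta-1,3-dien-1-yl]-2,6,6-trimethylcyclohexane-1,2-diol F4. CBr4/PPh3 in CH2Cl2 at −20 °C converts only the primary hydroxyl, by SN2, into (1R,2R)-1-[(1E,3E)-5-bromo-3-methylpenta-1,3-dien-1-yl]-2,6,6-trimethylcyclohexane-1,2-diol F5, and a second equivalent of PPh3 quaternises it to 5.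

Step 5. The risks are ionisation of the polyene-conjugated tertiary C6 hydroxyl during acetal cleavage (epimerisation or furanoid ether formation) and incomplete Z to E relaxation of the new bond. The fallback is acid-free, sets out from 9 and comes back at 11. Horner–Wadsworth–Emmons reaction with diethyl (cyanomethyl)phosphonate (NaH, THF, 0 °C) gives (2E,4E,6E,8E,10E,12E,14E)-15-[(1R,2R)-1,2-dihydroxy-2,6,6-trimethylcyclohexyl]-4,9,13-trimethylpentadeca-2,4,6,8,10,12,14-heptaenenitrile F6. iBu2AlH (4 equiv, CH2Cl2, −78 °C) followed by wet silica gel releases 11.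

**Further compounds**
F1 | step 1 | (5R,6S)-5,6-epoxy-5,6-dihydro-β-ionone (enantiomer of 2) | CC(=O)/C=C/[C@@]12O[C@]1(C)CCCC2(C)C
F2 | step 1 | (5S,6S)-5,6-dihydroxy-5,6-dihydro-β-ionone (enantiomer of 3) | CC(=O)/C=C/[C@]1(O)C(C)(C)CCC[C@]1(C)O
F3 | step 3 | ethyl (2E,4E)-5-[(1R,2R)-1,2-dihydroxy-2,6,6-trimethylcyclohexyl]-3-methylpenta-2,4-dienoate | CCOC(=O)/C=C(C)/C=C/[C@@]1(O)C(C)(C)CCC[C@@]1(C)O
F4 | step 3 | (1R,2R)-1-[(1E,3E)-5-hydroxy-3-methylpenta-1,3-dien-1-yl]-2,6,6-trimethylcyclohexane-1,2-diol | OC/C=C(C)/C=C/[C@@]1(O)C(C)(C)CCC[C@@]1(C)O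
F5 | step 3 | (1R,2R)-1-[(1E,3E)-5-bromo-3-methylpenta-1,3-dien-1-yl]-2,6,6-trimethylcyclohexane-1,2-diol | BrC/C=C(C)/C=C/[C@@]1(O)C(C)(C)CCC[C@@]1(C)O
F6 | step 5 | (2E,4E,6E,8E,10E,12E,14E)-15-[(1R,2R)-1,2-dihydroxy-2,6,6-trimethylcyclohexyl]-4,9,13-trimethylpentadeca-2,4,6,8,10,12,14-heptaenenitrile | N#C/C=C/C(C)=C/C=C/C=C(C)/C=C/C=C(C)/C=C/[C@@]1(O)C(C)(C)CCC[C@@]1(C)O
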